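**Plan**

Numbering: lactone O1, C2 (C=O), C3, C4, C5; exocyclic C6 on C3 carries ring B (3,4-dihydroxy-5-methoxyphenyl); C7 on C4 carries ring A (4-hydroxy-3-methoxyphenyl).
Retrosynthetic cuts, in order: O1–C2 (lactone reopened as a C2 8-aminoquinoline amide and a C5 silyl ether), C6–ring B (C–H arylation of a C3=C6H2 amide), C3=C6 (methylenation of the lactone), C4–C7 (Stobbe condensation of protected vanillin with dimethyl succinate).
Forward: the C7–C4 chain is joined first, the lactone ring is closed once to carry C4 through methylenation, it is opened to the amide, ring B is attached, and the lactone is closed again in the last step.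
Enabling feature: ring B on C6 lies cis to the C2 carbonyl across C3=C6, the one vinylic site that a C2-bound N,N-bidentate amide reaches through a five-membered palladacycle; this fixes the Z geometry.
Stereochemistry: C4 (S) is set by Rh-catalysed asymmetric hydrogenation of the Stobbe half-ester and is a spectator afterwards.

Key step: step 11

Assumption: the Et-DuPhos antipode used in step 3 is the one that delivers the S acid 5 (both antipodes are available); the sense is to be confirmed on lactone 7 by the sign of rotation against the known R series.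

**Route**

Step 1
Reactants: 1 vanillin (4-hydroxy-3-methoxybenzaldehyde)
Product: 2 3-methoxy-4-(methoxymethoxy)benzaldehyde
Conditions: MOMCl (1.3 equiv), i-Pr2NEt (1.6 equiv), CH2Cl2, 0 °C to rt
Reagents that add atoms: chloromethyl methyl ether (MOMCl), COCCl
Why: O-alkylation of the phenol (MOM protection) masks the acidic OH that would deactivate the aldehyde as its phenoxide in the Stobbe condensation, and the ether is removed only in the final acid step.

Step 2
Reactants: 2 3-methoxy-4-(methoxymethoxy)benzaldehyde; 3 dimethyl succinate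
Product: 4 (E)-3-(methoxycarbonyl)-4-[3-methoxy-4-(methoxymethoxy)phenyl]but-3-enoic acid
Conditions: 3 (1.5 equiv), NaOMe (2 equiv), MeOH, reflux; then 1 M HCl, 0 °C, pH 3
Reagents that add atoms: none
Why: The Stobbe condensation of a non-enolisable aromatic aldehyde with a succinic diester gives the E-alkylidene half-ester directly, with the two carboxyl carbons (later C2 and C5) differentiated as acid and ester.

Step 3
Reactants: 4 (E)-3-(methoxycarbonyl)-4-[3-methoxy-4-(methoxymethoxy)phenyl]but-3-enoic acid
Product: 5 (3S)-3-(methoxycarbonyl)-4-[3-methoxy-4-(methoxymethoxy)phenyl]butanoic acid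
Conditions: H2 (5 bar), [Rh(cod)(Et-DuPhos)]BF4 (0.5 mol%, antipode giving S), NaOMe (0.1 equiv), MeOH, rt
Reagents that add atoms: none
Why: Rh-catalysed asymmetric hydrogenation of an itaconate-type half-ester, in which carboxylate and alkene chelate the cationic rhodium bisphospholane so that hydrogen is delivered to one face and the ligand sets the C4 stereocentre.

Step 4
Reactants: 5 (3S)-3-(methoxycarbonyl)-4-[3-methoxy-4-(methoxymethoxy)phenyl]butanoic acid
Product: 7 (4S)-4-[3-methoxy-4-(methoxymethoxy)benzyl]dihydrofuran-2(3H)-one, via potassium hydroxy carboxylate 6 (not isolated)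
Conditions: KOH (1.0 equiv), EtOH; CaCl2, NaBH4, EtOH, −10 °C to rt; then 1 M HCl to pH 2–3, 0 °C to rt
Reagents that add atoms: none
Why: Chemoselective borohydride reduction, in which Ca(BH4)2 made in situ reduces the methyl ester while the carboxylate salt is inert, followed by lactonisation of the γ-hydroxy acid on mild acidification without touching C4.

Step 5
Reactants: 7 (4S)-4-[3-methoxy-4-(methoxymethoxy)benzyl]dihydrofuran-2(3H)-one
Product: 9 (4S)-4-[3-methoxy-4-(methoxymethoxy)benzyl]-3-methylidenedihydrofuran-2(3H)-one, via sodium formyl enolate 8 (not isolated)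
Conditions: NaH (1.1 equiv), HCO2Et (1.5 equiv), EtOH (cat.), Et2O, 0 °C to rt; then (CH2O)n (5 equiv), THF, 65 °C
Reagents that add atoms: formaldehyde (as paraformaldehyde), C=O
Why: α-Methylenation by Claisen formylation at C3, aldol addition of the enolate to formaldehyde and loss of formate builds the exocyclic C3=C6H2 with no more than about one equivalent of base present, so the allylic C4–H should not be removed.

Step 6
Reactants: 9 (4S)-4-[3-methoxy-4-(methoxymethoxy)benzyl]-3-methylidenedihydrofuran-2(3H)-one
Product: 12 (3S)-4-[(tert-butyldimethylsilyl)oxy]-3-[3-methoxy-4-(methoxymethoxy)benzyl]-2-methylidenebutanoic acid, via lithium hydroxy carboxylate 10 (not isolated), via silyl ether silyl ester 11 (not isolated)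
Conditions: LiOH·H2O (1.1 equiv), THF/H2O, 0 °C; evaporate; TBSCl (3 equiv), imidazole (6 equiv), DMF, rt; then K2CO3, MeOH/THF/H2O, rt; 0.5 M HCl to pH 4, 0 °C
Reagents that add atoms: lithium hydroxide, [Li+].[OH-]; tert-butyldimethylsilyl chloride (TBSCl), CC(C)(C)[Si](C)(C)Cl
Why: Saponification of the lactone, exhaustive silylation and selective solvolysis of the labile silyl ester is the standard way to hold a γ-hydroxy acid open, and it keeps the reactive C3=C6H2 acceptor away from a free nucleophilic amine.

Step 7
Reactants: 12 (3S)-4-[(tert-butyldimethylsilyl)oxy]-3-[3-methoxy-4-(methoxymethoxy)benzyl]-2-methylidenebutanoic acid; 13 8-aminoquinoline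
Product: 14 (3S)-4-[(tert-butyldimethylsilyl)oxy]-3-[3-methoxy-4-(methoxymethoxy)benzyl]-2-methylidene-N-(quinolin-8-yl)butanamide
Conditions: 13 (1.2 equiv), EDC·HCl (1.5 equiv), DMAP (1.0 equiv), CH2Cl2, 0 °C to rt
Reagents that add atoms: none
Why: DMAP-assisted carbodiimide amide coupling acylates the weakly nucleophilic 8-aminoquinoline under non-acidic conditions that spare the MOM and TBS ethers, placing the N,N-bidentate directing group on C2.

Step 8
Reactants: 15 2-hydroxy-3-methoxybenzaldehyde (o-vanillin)
Product: 16 2-hydroxy-5-iodo-3-methoxybenzaldehyde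
Conditions: NIS (1.05 equiv), TFA (0.1 equiv), MeCN, rt
Reagents that add atoms: N-iodosuccinimide (NIS), O=C1CCC(=O)N1I
Why: Electrophilic aromatic iodination goes para to the free phenol, the position that is also meta to the formyl group.

Step 9
Reactants: 16 2-hydroxy-5-iodo-3-methoxybenzaldehyde
Product: 17 5-iodo-3-methoxybenzene-1,2-diol
Conditions: 30% H2O2 (1.2 equiv), NaOH (1.05 equiv), H2O/THF, 0 °C to rt, N2
Reagents that add atoms: hydrogen peroxide, OO
Why: Dakin oxidation of an ortho-hydroxybenzaldehyde with alkaline hydrogen peroxide replaces the formyl group by hydroxyl through aryl migration to oxygen and leaves the aryl iodide untouched.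

Step 10
Reactants: 17 5-iodo-3-methoxybenzene-1,2-diol
Product: 18 5-iodo-1-methoxy-2,3-bis(methoxymethoxy)benzene
Conditions: MOMCl (3 equiv), i-Pr2NEt (4 equiv), CH2Cl2, 0 °C to rt
Reagents that add atoms: chloromethyl methyl ether (MOMCl), COCCl
Why: Double O-alkylation (MOM protection) of the air-sensitive catechol gives an aryl iodide without acidic protons and without substituents ortho to iodine, as the C–H arylation requires.

Step 11
Reactants: 14 (3S)-4-[(tert-butyldimethylsilyl)oxy]-3-[3-methoxy-4-(methoxymethoxy)benzyl]-2-methylidene-N-(quinolin-8-yl)butanamide; 18 5-iodo-1-methoxy-2,3-bis(methoxymethoxy)benzene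
Product: 19 (2Z,3S)-4-[(tert-butyldimethylsilyl)oxy]-2-[3-methoxy-4,5-bis(methoxymethoxy)benzylidene]-3-[3-methoxy-4-(methoxymethoxy)benzyl]-N-(quinolin-8-yl)butanamide
Conditions: 18 (3 equiv), Pd(OAc)2 (10 mol%), AgOAc (2.2 equiv), toluene, 110 °C, sealed tube, dark
Reagents that add atoms: none
Why: The deprotonated amide nitrogen and the quinoline nitrogen bind divalent palladium and hold it beside the single C6–H bond that is cis to the C2 carbonyl, where acetate-assisted concerted metalation–deprotonation gives a five-membered alkenyl palladacycle. Oxidative addition of iodide 18 to a tetravalent palladium aryl, C6–aryl reductive elimination and protonolysis of the Pd–N bond release 19, while AgOAc removes iodide as AgI and regenerates Pd(OAc)2. The closest known reaction type is the 8-aminoquinoline-directed, Z-selective β-C–H arylation of α-substituted acrylamides with aryl iodides under Pd(OAc)2 and AgOAc. No ring is closed and no stereocentre is created; the new element is the C3=C6 geometry, which is Z because the chelate can deliver the aryl group only to the carbonyl side, the opposite of a Heck or condensation outcome. The step needs single arylation at C6 rather than at the C4 methine or the C7 benzylic position, and no loss of configuration at C4: the tertiary C4–H and the six-membered palladacycle needed for C7 are both disfavoured, the remaining C6–H is trans to the chelate after one arylation, and the acetate-buffered medium should not deprotonate C4.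

Step 12
Reactants: 19 (2Z,3S)-4-[(tert-butyldimethylsilyl)oxy]-2-[3-methoxy-4,5-bis(methoxymethoxy)benzylidene]-3-[3-methoxy-4-(methoxymethoxy)benzyl]-N-(quinolin-8-yl)butanamide
Product: 20 (2Z,3S)-4-hydroxy-2-[3-methoxy-4,5-bis(methoxymethoxy)benzylidene]-3-[3-methoxy-4-(methoxymethoxy)benzyl]-N-(quinolin-8-yl)butanamide
Conditions: TBAF (1.2 equiv), AcOH (1.2 equiv), THF, 0 °C to rt, dark
Reagents that add atoms: none
Why: Fluoride-induced Si–O cleavage (desilylation) frees the C5 hydroxyl, and the acetic acid buffer keeps the allylic C4–H and the Z alkene away from basic alkoxide.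

Step 13
Reactants: 20 (2Z,3S)-4-hydroxy-2-[3-methoxy-4,5-bis(methoxymethoxy)benzylidene]-3-[3-methoxy-4-(methoxymethoxy)benzyl]-N-(quinolin-8-yl)butanamide
Product: 21 (3Z,4S)-3-(3,4-dihydroxy-5-methoxybenzylidene)-4-(4-hydroxy-3-methoxybenzyl)dihydrofuran-2(3H)-one (target)
Conditions: HCl (1.25 M in MeOH), 45 °C, dark; NaHCO3 work-up
Reagents that add atoms: none
Why: Acid-catalysed N-to-O acyl transfer (lactonisation), in which the C5 hydroxyl attacks the protonated amide in a 5-exo-trig closure that expels 8-aminoquinoline, runs alongside transacetalisation of the three MOM ethers to dimethoxymethane, and the acidic medium avoids the dienolate that would epimerise C4.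

**Compound list**

1 | vanillin (4-hydroxy-3-methoxybenzaldehyde) | COc1cc(C=O)ccc1O | starting material
2 | 3-methoxy-4-(methoxymethoxy)benzaldehyde | COCOc1ccc(C=O)cc1OC | intermediate
3 | dimethyl succinate | COC(=O)CCC(=O)OC | starting material
4 | (E)-3-(methoxycarbonyl)-4-[3-methoxy-4-(methoxymethoxy)phenyl]but-3-enoic acid | COC(=O)/C(CC(=O)O)=C/c1ccc(OCOC)c(OC)c1 | intermediate
5 | (3S)-3-(methoxycarbonyl)-4-[3-methoxy-4-(methoxymethoxy)phenyl]butanoic acid | COCOc1ccc(C[C@@H](CC(=O)O)C(=O)OC)cc1OC | intermediate
6 | potassium (3S)-4-hydroxy-3-[3-methoxy-4-(methoxymethoxy)benzyl]butanoate | COCOc1ccc(C[C@@H](CC(=O)[O-])CO)cc1OC.[K+] | intermediate (not isolated)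
7 | (4S)-4-[3-methoxy-4-(methoxymethoxy)benzyl]dihydrofuran-2(3H)-one | COCOc1ccc(C[C@@H]2COC(=O)C2)cc1OC | intermediate
8 | sodium enolate of (4S)-3-formyl-4-[3-methoxy-4-(methoxymethoxy)benzyl]dihydrofuran-2(3H)-one | COCOc1ccc(C[C@@H]2COC(=O)C2=C[O-])cc1OC.[Na+] | intermediate (not isolated)
9 | (4S)-4-[3-methoxy-4-(methoxymethoxy)benzyl]-3-methylidenedihydrofuran-2(3H)-one | COCOc1ccc(C[C@@H]2COC(=O)C2=C)cc1OC | intermediate
10 | lithium (3S)-4-hydroxy-3-[3-methoxy-4-(methoxymethoxy)benzyl]-2-methylidenebutanoate | COCOc1ccc(C[C@@H](C(=C)C(=O)[O-])CO)cc1OC.[Li+] | intermediate (not isolated)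
11 | tert-butyldimethylsilyl (3S)-4-[(tert-butyldimethylsilyl)oxy]-3-[3-methoxy-4-(methoxymethoxy)benzyl]-2-methylidenebutanoate | COCOc1ccc(C[C@@H](C(=C)C(=O)O[Si](C)(C)C(C)(C)C)CO[Si](C)(C)C(C)(C)C)cc1OC | intermediate (not isolated)
12 | (3S)-4-[(tert-butyldimethylsilyl)oxy]-3-[3-methoxy-4-(methoxymethoxy)benzyl]-2-methylidenebutanoic acid | COCOc1ccc(C[C@@H](C(=C)C(=O)O)CO[Si](C)(C)C(C)(C)C)cc1OC | intermediate
13 | 8-aminoquinoline | Nc1cccc2cccnc12 | starting material
14 | (3S)-4-[(tert-butyldimethylsilyl)oxy]-3-[3-methoxy-4-(methoxymethoxy)benzyl]-2-methylidene-N-(quinolin-8-yl)butanamide | C=C(C(=O)Nc1cccc2cccnc12)[C@H](Cc1ccc(OCOC)c(OC)c1)CO[Si](C)(C)C(C)(C)C | intermediate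
15 | 2-hydroxy-3-methoxybenzaldehyde (o-vanillin) | COc1cccc(C=O)c1O | starting material
16 | 2-hydroxy-5-iodo-3-methoxybenzaldehyde | COc1cc(I)cc(C=O)c1O | intermediate
17 | 5-iodo-3-methoxybenzene-1,2-diol | COc1cc(I)cc(O)c1O | intermediate
18 | 5-iodo-1-methoxy-2,3-bis(methoxymethoxy)benzene | COc1cc(I)cc(OCOC)c1OCOC | intermediate
19 | (2Z,3S)-4-[(tert-butyldimethylsilyl)oxy]-2-[3-methoxy-4,5-bis(methoxymethoxy)benzylidene]-3-[3-methoxy-4-(methoxymethoxy)benzyl]-N-(quinolin-8-yl)butanamide | O=C(Nc1cccc2cccnc12)/C(=C\c1cc(OCOC)c(OCOC)c(OC)c1)[C@H](Cc1ccc(OCOC)c(OC)c1)CO[Si](C)(C)C(C)(C)C | intermediate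
20 | (2Z,3S)-4-hydroxy-2-[3-methoxy-4,5-bis(methoxymethoxy)benzylidene]-3-[3-methoxy-4-(methoxymethoxy)benzyl]-N-(quinolin-8-yl)butanamide | O=C(Nc1cccc2cccnc12)/C(=C\c1cc(OCOC)c(OCOC)c(OC)c1)[C@H](Cc1ccc(OCOC)c(OC)c1)CO | intermediate
21 | (3Z,4S)-3-(3,4-dihydroxy-5-methoxybenzylidene)-4-(4-hydroxy-3-methoxybenzyl)dihydrofuran-2(3H)-one | COc1cc(C[C@@H]2COC(=O)/C2=C\c2cc(O)c(O)c(OC)c2)ccc1O | target

**Count and risks**

Total step count: 13. Longest linear sequence: 10 steps (steps 1–7 and 11–13); steps 8–10 make the ring B iodide.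

Most likely to fail, step 11. The branched C4 substituent may slow cyclometalation so that a Heck-type carbopalladation of the 1,1-disubstituted alkene competes, giving the wrong geometry, double-bond migration or low conversion. The fallback gives up chelate control and corrects the geometry with light. It sets out from lactone 7 and iodide 18. Iodine–magnesium exchange on 18 (i-PrMgCl·LiCl, THF, −20 °C) and quenching with DMF should give 3-methoxy-4,5-bis(methoxymethoxy)benzaldehyde F1. The lithium enolate of 7 (LiN(i-Pr)2, THF, −78 °C) adds to F1 to give the aldol adduct F2 as a mixture at the carbinol centre. Mesylation (MsCl, Et3N, CH2Cl2, 0 °C) gives the mesylate F3, and DBU then eliminates it to the E-benzylidene lactone tris(MOM) ether F4. Irradiation at 450 nm with fac-Ir(ppy)3 as triplet sensitiser in degassed MeCN (energy-transfer E-to-Z isomerisation of a cinnamate-type alkene) should enrich the Z-benzylidene lactone tris(MOM) ether F5, with recovered F4 recycled. HCl in MeOH as in step 13 removes the three MOM groups and the sequence comes back to the route at target 21.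

Second, step 13. Expulsion of 8-aminoquinoline may be slow, and the prolonged acid treatment then needed could let the electron-rich C3=C6 bond equilibrate from Z to E or leave partly deprotected material. The fallback activates the amide first so that the acyl group leaves under mild conditions. It sets out from 19. Boc2O and DMAP in MeCN should give the N-Boc amide F6. LiOH and H2O2 in THF/H2O at 0 °C cleave the twisted imide to the Z-configured silyloxy acid F7, with the auxiliary leaving as its Boc carbamate. Brief treatment with HCl in MeOH at rt then removes the silyl group, lets the γ-hydroxy acid lactonise spontaneously and cleaves the MOM ethers, coming back to the route at target 21.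

Third, step 5. Formylation of the β-branched lactone may be incomplete, and alkoxide present during the formaldehyde stage may move the new double bond into the ring or deprotonate C4, eroding the stereocentre. The fallback uses a weakly acidic decarboxylative methylenation instead. It sets out from lactone 7. Carboxylation with MeOMgOCO2Me in DMF at 125 °C and cold acidification should give the α-carboxy lactone F8. Aqueous HCHO, Et2NH, NaOAc and AcOH (Mannich reaction with loss of CO2 and amine) then give the methylene lactone, coming back to the route at 9.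

**Further compounds**

F1 | step 11 | 3-methoxy-4,5-bis(methoxymethoxy)benzaldehyde | COc1cc(C=O)cc(OCOC)c1OCOC
F2 | step 11 | (4S)-3-{hydroxy[3-methoxy-4,5-bis(methoxymethoxy)phenyl]methyl}-4-[3-methoxy-4-(methoxymethoxy)benzyl]dihydrofuran-2(3H)-one | COCOc1ccc(C[C@@H]2COC(=O)C2C(O)c2cc(OCOC)c(OCOC)c(OC)c2)cc1OC
F3 | step 11 | methanesulfonate of F2 at the carbinol oxygen | COCOc1ccc(C[C@@H]2COC(=O)C2C(OS(C)(=O)=O)c2cc(OCOC)c(OCOC)c(OC)c2)cc1OC
F4 | step 11 | (3E,4S)-3-[3-methoxy-4,5-bis(methoxymethoxy)benzylidene]-4-[3-methoxy-4-(methoxymethoxy)benzyl]dihydrofuran-2(3H)-one | COCOc1ccc(C[C@@H]2COC(=O)/C2=C/c2cc(OCOC)c(OCOC)c(OC)c2)cc1OC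
F5 | step 11 | (3Z,4S)-3-[3-methoxy-4,5-bis(methoxymethoxy)benzylidene]-4-[3-methoxy-4-(methoxymethoxy)benzyl]dihydrofuran-2(3H)-one | COCOc1ccc(C[C@@H]2COC(=O)/C2=C\c2cc(OCOC)c(OCOC)c(OC)c2)cc1OC
F6 | step 13 | tert-butyl N-{(2Z,3S)-4-[(tert-butyldimethylsilyl)oxy]-2-[3-methoxy-4,5-bis(methoxymethoxy)benzylidene]-3-[3-methoxy-4-(methoxymethoxy)benzyl]butanoyl}-N-(quinolin-8-yl)carbamate | CC(C)(C)OC(=O)N(c1cccc2cccnc12)C(=O)/C(=C\c1cc(OCOC)c(OCOC)c(OC)c1)[C@H](Cc1ccc(OCOC)c(OC)c1)CO[Si](C)(C)C(C)(C)C
F7 | step 13 | (2Z,3S)-4-[(tert-butyldimethylsilyl)oxy]-2-[3-methoxy-4,5-bis(methoxymethoxy)benzylidene]-3-[3-methoxy-4-(methoxymethoxy)benzyl]butanoic acid | OC(=O)/C(=C\c1cc(OCOC)c(OCOC)c(OC)c1)[C@H](Cc1ccc(OCOC)c(OC)c1)CO[Si](C)(C)C(C)(C)C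
F8 | step 5 | (4S)-4-[3-methoxy-4-(methoxymethoxy)benzyl]-2-oxotetrahydrofuran-3-carboxylic acid | COCOc1ccc(C[C@@H]2COC(=O)C2C(=O)O)cc1OC
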